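The strategy rests on cutting the two C2–CH2 bonds that hold the 2-phenylethyl chains on the pyranone rings. In unit A (7-oxygenated, biaryl bond at C6) and unit B (8'-oxygenated, biaryl bond at C5'), C2 and C2' each sit at the β-end of a C2=C3–C4=O enone. A carboxyl group on C3/C3' turns each into a strong acceptor for a nucleophilic alkyl radical. A single electrolysis of the N-hydroxyphthalimide ester of 3-phenylpropanoic acid with 7,8'-dimethoxy-6,5'-bichromone-3,3'-dicarboxylic acid, which carries hydrogen at C2 and C2', should form both bonds, expel four CO2 and leave a bis-chromanone. Dehydrogenation and ether cleavage then give the target.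

Key step: step 11

Assumption: rotation about the C6–C5' axis (only the C7 oxygen and C4a' stand ortho to it) is taken to be fast at room temperature, so no axial configuration has to be set, in line with the stereo-free SMILES of the target.

Remark on the precursor:
- The key step does create two stereocentres (C2, C2'). They are uncontrolled and are removed again in step 12.
- Both phenols stay as methyl ethers through the electrolysis, because free phenols would be oxidised at the anode and would quench alkyl radicals.
- Diacid 11 is deprotonated in the cell by iPr2NEt, which dissolves it and makes it harder to reduce.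

Step 1
Reactants: 1 1-(2-hydroxy-4-methoxyphenyl)ethanone (paeonol)
Product: 2 1-(5-bromo-2-hydroxy-4-methoxyphenyl)ethanone
Conditions: NBS (1.05 equiv), MeCN, 0 °C to rt
Reagents that add atoms: N-bromosuccinimide O=C1CCC(=O)N1Br
Why: Electrophilic aromatic bromination; C5 is para to the phenol and ortho to the methoxy group, whereas the doubly activated C3 is shielded between two oxygens, so the 5-bromide should be the main product.

Step 2
Reactants: 2 1-(5-bromo-2-hydroxy-4-methoxyphenyl)ethanone
Product: 3 1-[2-hydroxy-4-methoxy-5-(4,4,5,5-tetramethyl-1,3,2-dioxaborolan-2-yl)phenyl]ethanone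
Conditions: B2pin2 (1.2 equiv), KOAc (3 equiv), Pd(dppf)Cl2 (4 mol %), 1,4-dioxane, 90 °C, N2
Reagents that add atoms: bis(pinacolato)diboron CC1(C)OB(OC1(C)C)B1OC(C)(C)C(C)(C)O1
Why: Miyaura borylation; zerovalent palladium inserts into the C–Br bond and acetate-assisted transmetalation installs the boronate, while the weak base leaves the hydrogen-bonded phenol and the ketone alone.

Step 3
Reactants: 4 2,3-dimethoxybenzaldehyde
Product: 5 6-bromo-2,3-dimethoxybenzaldehyde
Conditions: NBS (1.3 equiv), DMF, rt
Reagents that add atoms: N-bromosuccinimide O=C1CCC(=O)N1Br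
Why: Electrophilic aromatic bromination; the in-plane 3-methoxy group directs para to C6 while the flanked 2-methoxy group is twisted out of conjugation, which is the established regiochemistry for this aldehyde under these conditions.

Step 4
Reactants: 5 6-bromo-2,3-dimethoxybenzaldehyde
Product: 6 rac-1-(6-bromo-2,3-dimethoxyphenyl)ethanol
Conditions: MeMgBr (1.2 equiv), THF, 0 °C; then aq NH4Cl
Reagents that add atoms: methylmagnesium bromide C[Mg]Br
Why: Grignard 1,2-addition to the aldehyde; MeMgBr does not exchange with the aryl bromide at 0 °C, and the carbinol centre forms racemic and is removed in step 5.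

Step 5
Reactants: 6 rac-1-(6-bromo-2,3-dimethoxyphenyl)ethanol
Product: 7 1-(6-bromo-2,3-dimethoxyphenyl)ethanone
Conditions: Dess–Martin periodinane (1.2 equiv), CH2Cl2, rt
Reagents that add atoms: none
Why: Dess–Martin oxidation of a hindered secondary benzylic alcohol under mild conditions that leave the aryl bromide and the ethers untouched.

Step 6
Reactants: 3 1-[2-hydroxy-4-methoxy-5-(4,4,5,5-tetramethyl-1,3,2-dioxaborolan-2-yl)phenyl]ethanone; 7 1-(6-bromo-2,3-dimethoxyphenyl)ethanone
Product: 8 1-[5-(2-acetyl-3,4-dimethoxyphenyl)-2-hydroxy-4-methoxyphenyl]ethanone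
Conditions: Pd(OAc)2 (3 mol %), SPhos (2-dicyclohexylphosphino-2',6'-dimethoxybiphenyl, 6 mol %), K3PO4 (3 equiv), toluene/H2O, 80 °C, N2
Reagents that add atoms: none
Why: Suzuki–Miyaura coupling; the ortho-acetyl group speeds oxidative addition into 7, which is kept as the neutral dimethyl ether, the electron-rich boronate 3 transmetalates readily, and the bulky biarylphosphine copes with the two ortho substituents beside the new bond.

Step 7
Reactants: 8 1-[5-(2-acetyl-3,4-dimethoxyphenyl)-2-hydroxy-4-methoxyphenyl]ethanone
Product: 9 1-[5-(2-acetyl-3-hydroxy-4-methoxyphenyl)-2-hydroxy-4-methoxyphenyl]ethanone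
Conditions: BCl3 (3 equiv, 1 M in CH2Cl2), CH2Cl2, −78 to 0 °C; then H2O
Reagents that add atoms: none
Why: Chelation-directed aryl methyl ether cleavage; BCl3 bound to the ring B carbonyl removes only the adjacent out-of-plane methoxy group, as is general for 2-methoxyaryl ketones, while the neighbouring methoxy group and the ring A methoxy group para to a boron-complexed ketone should stay.

Step 8
Reactants: 9 1-[5-(2-acetyl-3-hydroxy-4-methoxyphenyl)-2-hydroxy-4-methoxyphenyl]ethanone
Product: 10 7,8'-dimethoxy-4,4'-dioxo-4H,4'H-6,5'-bichromene-3,3'-dicarbaldehyde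
Conditions: POCl3 (10 equiv), DMF, 0 °C to 55 °C; then ice-water
Reagents that add atoms: N,N-dimethylformamide CN(C)C=O (C2, C2' and both formyl carbons); water O (both aldehyde oxygens)
Why: Vilsmeier–Haack formylative cyclisation, the standard 3-formylchromone synthesis from 2-hydroxyacetophenones; each acetyl methyl group takes up two C1 units from the chloroiminium salt, the phenol closes the pyranone with loss of dimethylamine, and water frees the aldehyde.

Step 9
Reactants: 10 7,8'-dimethoxy-4,4'-dioxo-4H,4'H-6,5'-bichromene-3,3'-dicarbaldehyde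
Product: 11 7,8'-dimethoxy-4,4'-dioxo-4H,4'H-6,5'-bichromene-3,3'-dicarboxylic acid
Conditions: NaClO2 (5 equiv), sulfamic acid (6 equiv), CH2Cl2/H2O, 0 °C to rt
Reagents that add atoms: sodium chlorite [Na+].[O-]Cl=O
Why: Pinnick-type chlorite oxidation as routinely used for 3-formylchromones; chlorous acid oxidises the aldehydes at low pH, where the base-sensitive pyranones are safe, and sulfamic acid traps hypochlorous acid before it can chlorinate the methoxyarenes.

Step 10
Reactants: 12 3-phenylpropanoic acid; 13 N-hydroxyphthalimide
Product: 14 1,3-dioxoisoindolin-2-yl 3-phenylpropanoate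
Conditions: DCC (1.1 equiv), DMAP (10 mol %), CH2Cl2, rt
Reagents that add atoms: none
Why: Steglich-type carbodiimide esterification of the acid with the N-hydroxy imide, the standard preparation of redox-active esters.

Step 11
Reactants: 11 7,8'-dimethoxy-4,4'-dioxo-4H,4'H-6,5'-bichromene-3,3'-dicarboxylic acid; 14 1,3-dioxoisoindolin-2-yl 3-phenylpropanoate
Product: 16 7,8'-dimethoxy-2,2'-bis(2-phenylethyl)-6,5'-bichroman-4,4'-dione (mixture of diastereomers), via bis-β-keto acid 15 (not isolated)
Conditions: undivided cell, graphite-felt cathode, graphite anode, constant current at low current density (about 6 F per mol of 11), 14 (4 equiv, in two portions), iPr2NEt (6 equiv), nBu4NBF4 (0.1 M), dry N,N-dimethylacetamide, N2, rt; then 40 °C; aqueous work-up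
Reagents that add atoms: none
Why: Proposed new method: the carbon cathode passes one electron to 14, whose radical anion cleaves at N–O and loses CO2 to give the primary 2-phenylethyl radical; this nucleophilic radical adds to the unsubstituted, electron-poor C2 and C2' of 11, each adduct radical at C3, flanked by ketone and carboxyl, takes a second electron and a proton to reach 15, and each β-keto acid then loses CO2. The closest known reaction types are the visible-light photoredox doubly decarboxylative Giese addition of N-(acyloxy)phthalimides to chromone-3-carboxylic acids, which gives 2-alkylchroman-4-ones, and the cathodic Giese addition of the same esters to acrylates and enones in undivided cells; new here are the electrode as electron source for this acceptor class and the twofold run on one molecule. No ring is closed. C2 and C2' become stereocentres with no controlling element, so 16 should form as a mixture of racemic diastereomers, which does no harm because step 12 makes both carbons planar again. The step needs attack at C2/C2' only, which the C3 carboxyl secures by polarising the alkene and stabilising the adduct radical, and it needs 14 to be reduced before the acceptor, which deprotonation of 11 by iPr2NEt (a carboxylate is harder to reduce) and a standing excess of 14 at constant current should secure. iPr2NEt is oxidised at the anode in preference to the carboxylates and methoxyarenes and releases the protons that the cathodic events consume.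

Step 12
Reactants: 16 7,8'-dimethoxy-2,2'-bis(2-phenylethyl)-6,5'-bichroman-4,4'-dione (mixture of diastereomers)
Product: 17 7,8'-dimethoxy-2,2'-bis(2-phenylethyl)-4H,4'H-6,5'-bichromene-4,4'-dione
Conditions: I2 (20 mol %), DMSO, 120 °C, stopped as soon as 16 is consumed
Reagents that add atoms: none
Why: Iodine-catalysed dehydrogenation in DMSO of the flavanone-to-flavone type; enolisation, C3 iodination and loss of HI build each C2=C3 bond, DMSO reoxidises HI, and any retro-oxa-Michael-opened hydroxy enone is funnelled to the same chromone.

Step 13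
Reactants: 17 7,8'-dimethoxy-2,2'-bis(2-phenylethyl)-4H,4'H-6,5'-bichromene-4,4'-dione
Product: 18 7,8'-dihydroxy-2,2'-bis(2-phenylethyl)-4H,4'H-6,5'-bichromene-4,4'-dione (CNP0279305.0)
Conditions: BBr3 (8 equiv), CH2Cl2, −78 °C to rt; then H2O
Reagents that add atoms: none
Why: Lewis-acid aryl methyl ether cleavage with BBr3, used in excess because both pyranone carbonyls bind boron; the chromone rings and the saturated side chains are inert to it.

Compound list

1 | 1-(2-hydroxy-4-methoxyphenyl)ethanone (paeonol) | CC(=O)c1ccc(OC)cc1O | starting material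
2 | 1-(5-bromo-2-hydroxy-4-methoxyphenyl)ethanone | CC(=O)c1cc(Br)c(OC)cc1O | intermediate
3 | 1-[2-hydroxy-4-methoxy-5-(4,4,5,5-tetramethyl-1,3,2-dioxaborolan-2-yl)phenyl]ethanone | CC(=O)c1cc(B2OC(C)(C)C(C)(C)O2)c(OC)cc1O | intermediate
4 | 2,3-dimethoxybenzaldehyde | COc1cccc(C=O)c1OC | starting material
5 | 6-bromo-2,3-dimethoxybenzaldehyde | COc1ccc(Br)c(C=O)c1OC | intermediate
6 | rac-1-(6-bromo-2,3-dimethoxyphenyl)ethanol | COc1ccc(Br)c(C(C)O)c1OC | intermediate
7 | 1-(6-bromo-2,3-dimethoxyphenyl)ethanone | COc1ccc(Br)c(C(C)=O)c1OC | intermediate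
8 | 1-[5-(2-acetyl-3,4-dimethoxyphenyl)-2-hydroxy-4-methoxyphenyl]ethanone | CC(=O)c1cc(-c2ccc(OC)c(OC)c2C(C)=O)c(OC)cc1O | intermediate
9 | 1-[5-(2-acetyl-3-hydroxy-4-methoxyphenyl)-2-hydroxy-4-methoxyphenyl]ethanone | CC(=O)c1cc(-c2ccc(OC)c(O)c2C(C)=O)c(OC)cc1O | intermediate
10 | 7,8'-dimethoxy-4,4'-dioxo-4H,4'H-6,5'-bichromene-3,3'-dicarbaldehyde | O=Cc1coc2cc(OC)c(-c3ccc(OC)c4occ(C=O)c(=O)c34)cc2c1=O | intermediate
11 | 7,8'-dimethoxy-4,4'-dioxo-4H,4'H-6,5'-bichromene-3,3'-dicarboxylic acid | O=C(O)c1coc2cc(OC)c(-c3ccc(OC)c4occ(C(=O)O)c(=O)c34)cc2c1=O | intermediate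
12 | 3-phenylpropanoic acid | O=C(O)CCc1ccccc1 | starting material
13 | N-hydroxyphthalimide | O=C1c2ccccc2C(=O)N1O | starting material
14 | 1,3-dioxoisoindolin-2-yl 3-phenylpropanoate | O=C(CCc1ccccc1)ON1C(=O)c2ccccc2C1=O | intermediate
15 | 7,8'-dimethoxy-4,4'-dioxo-2,2'-bis(2-phenylethyl)-6,5'-bichromane-3,3'-dicarboxylic acid (stereoisomer mixture; formal double adduct, each half decarboxylates on its own) | O=C1C(C(=O)O)C(CCc2ccccc2)Oc2cc(OC)c(-c3ccc(OC)c4OC(CCc5ccccc5)C(C(=O)O)C(=O)c34)cc12 | intermediate
16 | 7,8'-dimethoxy-2,2'-bis(2-phenylethyl)-6,5'-bichroman-4,4'-dione (mixture of racemic diastereomers) | O=C1CC(CCc2ccccc2)Oc2cc(OC)c(-c3ccc(OC)c4OC(CCc5ccccc5)CC(=O)c34)cc12 | intermediate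
17 | 7,8'-dimethoxy-2,2'-bis(2-phenylethyl)-4H,4'H-6,5'-bichromene-4,4'-dione | O=c1cc(CCc2ccccc2)oc2cc(OC)c(-c3ccc(OC)c4oc(CCc5ccccc5)cc(=O)c34)cc12 | intermediate
18 | 7,8'-dihydroxy-2,2'-bis(2-phenylethyl)-4H,4'H-6,5'-bichromene-4,4'-dione (CNP0279305.0) | O=c1cc(CCc2ccccc2)oc2cc(O)c(-c3ccc(O)c4oc(CCc5ccccc5)cc(=O)c34)cc12 | target

Total step count: 13.
Longest linear sequence: 10 (steps 3, 4, 5, 6, 7, 8, 9, 11, 12, 13).

Steps most likely to fail

1. Step 11.
   - What may go wrong: the acceptor may be reduced directly at the cathode. The primary radical may be reduced or may dimerise at the electrode surface before it meets the acceptor. The reaction may also stall after the first of the two additions.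
   - Fallback (known ionic chemistry, the classical entry to 2-(2-phenylethyl)chromones): setting out from 9, a twofold crossed Claisen condensation of both acetyl methyl groups with ethyl 3-phenylpropanoate (NaH in excess, THF, reflux) would give 1-[5-[3-hydroxy-4-methoxy-2-(3-oxo-5-phenylpentanoyl)phenyl]-2-hydroxy-4-methoxyphenyl]-5-phenylpentane-1,3-dione F1. Acid-catalysed cyclodehydration of this compound (HCl, MeOH, reflux) closes both pyranones. The route is rejoined at 17.

2. Step 12.
   - What may go wrong: iodination and elimination may be slow in the peri-crowded ring of unit B, or the oxidation may run on into the C2 side chains.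
   - Fallback (a palladium-mediated dehydrogenation with a fixed oxidant count instead of a halogen-based one): setting out from 16, soft enolisation (TMSOTf, Et3N, CH2Cl2, 0 °C) would give 7,8'-dimethoxy-2,2'-bis(2-phenylethyl)-4,4'-bis(trimethylsilyloxy)-2H,2'H-6,5'-bichromene F2. Saegusa–Ito oxidation with Pd(OAc)2 (2.2 equiv, MeCN, rt) proceeds through the divalent palladium enolates and β-hydride elimination of the C2 hydrogens. The route is rejoined at 17.

3. Step 8.
   - What may go wrong: enolisation may be sluggish and the second formylation incomplete at the twisted acetyl group of ring B, with competing electrophilic attack on the activated arenes.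
   - Fallback (staged introduction of the two C1 units): setting out from 9, heating with N,N-dimethylformamide dimethyl acetal (toluene, 100 °C) would give, under neutral conditions, (E)-3-(dimethylamino)-1-[5-[2-[(E)-3-(dimethylamino)prop-2-enoyl]-3-hydroxy-4-methoxyphenyl]-2-hydroxy-4-methoxyphenyl]prop-2-en-1-one F3. Its nucleophilic α-carbons are then formylated with the preformed chloroiminium salt (POCl3/DMF, CH2Cl2, 0 °C). This triggers the electrophile-induced chromone annulation typical of o-hydroxyaryl enaminones, and aqueous hydrolysis rejoins the route at 10.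

Further compounds

F1 | step 11 | 1-[5-[3-hydroxy-4-methoxy-2-(3-oxo-5-phenylpentanoyl)phenyl]-2-hydroxy-4-methoxyphenyl]-5-phenylpentane-1,3-dione | O=C(CCc1ccccc1)CC(=O)c1cc(-c2ccc(OC)c(O)c2C(=O)CC(=O)CCc2ccccc2)c(OC)cc1O
F2 | step 12 | 7,8'-dimethoxy-2,2'-bis(2-phenylethyl)-4,4'-bis(trimethylsilyloxy)-2H,2'H-6,5'-bichromene | C[Si](C)(C)OC1=CC(CCc2ccccc2)Oc2cc(OC)c(-c3ccc(OC)c4OC(CCc5ccccc5)C=C(O[Si](C)(C)C)c34)cc12
F3 | step 8 | (E)-3-(dimethylamino)-1-[5-[2-[(E)-3-(dimethylamino)prop-2-enoyl]-3-hydroxy-4-methoxyphenyl]-2-hydroxy-4-methoxyphenyl]prop-2-en-1-one | CN(C)/C=C/C(=O)c1cc(-c2ccc(OC)c(O)c2C(=O)/C=C/N(C)C)c(OC)cc1O
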